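## Structural features

The target is a diaryl ether without any stereocentre: two benzene rings are held together only by the oxygen between C2 of ring A and C1' of ring B. Ring A is pentasubstituted in an unbroken sequence (C1 CO2CH3, C2 O-aryl, C3 OCH3, C4 Cl, C5 OH), with C6–H as its only free position. Ring B carries C1' O-aryl, C3' CH3, C5' OH and C6' CO2H, so its carboxyl sits between two oxygens. The ether oxygen is flanked by two ortho substituents on ring A and one on ring B, which makes a classical substitution or copper coupling at this bond slow. The fragile points are the aryl chloride (lost under catalytic hydrogenolysis), the 2,6-dioxygenated ring B acid (prone to protodecarboxylation in hot strong acid), and the 2-aryloxybenzoate unit, which closes to a xanthone whenever an aryl anion or an acylium ion is generated next to it. The real difficulty is positional and differential: chlorine must lie between the two oxygens of ring A, the carboxyl between the two oxygens of ring B, the ether must form at a crowded phenol, and only one of two aromatic carboxyl groups may end as a methyl ester. The key step exploits the contiguous triad C1' (O-aryl), C6' (CO2H), C5' (OH) of ring B, which is what results when an oxygen nucleophile and CO2 add across the C1'–C6' triple bond of an aryne whose C5' oxygen steers the nucleophile to C1'. The unequal crowding of the two carboxyl groups (one ortho neighbour on ring A, two on ring B) is the handle for the later mono-esterification.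

## Logic of the disconnections

23 ⇒ 22. The phenolic O–H bonds at C5 and C5' are traced back to O–benzyl bonds. Both phenols must stay masked through base, organolithium and aryne chemistry. Benzyl can be put on ring A during the oxygenation step and on ring B before metalation, and a Lewis acid removes it without the hydrogenolysis that would endanger C4–Cl. The skeleton is unchanged. The forward cleavage must spare the C3 methyl ether, the ring A methyl ester and the free ring B acid.

22 ⇒ 21. The O–CH3 bond of the ring A ester is cut. Ring A has to pass through the coupling as a carboxylate, because an ester would be attacked by the neighbouring aryl anion and close a xanthone, so the methyl group can only arrive afterwards. The gain is that 21 is the direct product of the key step. The forward step must choose the C1 carboxyl (one ortho neighbour) over the C6' carboxyl (two ortho oxygens), so it has to be an addition–elimination esterification under kinetic control and not a carboxylate alkylation.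

21 ⇒ 7 + 16 + 17. The bonds O–C1' and C6'–C(carboxyl) are cut, the two bonds that a nucleophile and an electrophile form across an aryne. The cut splits the molecule at the ether into two rings of similar size and places the ring B carboxyl between its two oxygens without a separate, unselective carboxylation. It also replaces a slow substitution at a crowded phenol by addition to an aryne, which is indifferent to ortho substituents on the nucleophile. The demands are that the oxygen adds at C1' and not C6', that the aryl anion takes up 17 faster than a proton, and that ring A offers the anion no electrophile.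

7 ⇒ 6 ⇒ 4. The C1–C(carboxyl) bond of ring A is cut, the carbon being introduced as a formyl group and then oxidised. In 4 the only free position ortho to the hydroxyl is C1, so an ortho-specific formylation has a single site. The gain is a hydroquinone mono-ether without carbon substituents. The formylation must be strictly ortho, and the oxidation must not chlorinate or oxidise the electron-rich ring.

4 ⇒ 1. The C–O bond of the hydroxyl that later becomes the ether oxygen and the O–benzyl bond at C5 are cut. In 1 the chlorine already lies between two oxygens, so no electrophilic chlorination is needed; in a 3,5-dioxygenated benzoate such a chlorination would be expected to go ortho to the carboxyl and not between the oxygens. The missing oxygen is para to the hydroxyl of 1, the position a persulfate oxidation delivers. The demand is that the two oxygens of the resulting hydroquinone are told apart, which is met by holding the new one as a sulfate (2, 3) while the old one is benzylated.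

16 ⇒ 14 ⇒ 10 ⇒ 9 ⇒ 8. The S–O bond of the triflate, the C–Si bond, the carbamoyl C–O bond and the O–benzyl bond are cut in turn. Silicon must sit on the carbon between the two oxygens, which is exactly where two directing groups cooperate in a metalation, and the carbamate is a directing group that comes off under mild base. The gain is the symmetric, cheap diol 8. The demands are a mono-benzylation of a symmetric diol and a ring metalation that outruns deprotonation of the benzylic CH2.

## Other disconnections considered

Alternative 1: Ring B is cut at C5'–C6' and built last from an open chain attached to ring A as a vinyl aryl ether, the heptadienedioate A1. KOC(CH3)3 would remove a proton from the doubly allylic C2' methylene; the carbon α to the tert-butyl ester (C6') would attack the methyl ester carbonyl (C5') in a Dieckmann-type 6-exo-trig closure, and loss of methoxide and enolization would give phenol A2.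
- In its favour: the two carboxyl groups are different esters from the outset, so A2 needs a single acid treatment (tert-butyl ester and methoxymethyl ether fall together) to reach 23. On carboxyl differentiation this plan is better than the chosen one, which must separate two free acids by rate, and it has no aryne site selectivity to control.
- Against it here: A1 contains a second methyl ester, on ring A ortho to the enol ether oxygen, which the same C6' nucleophile can reach through an equally favourable six-membered transition state to give a chromone. β-Aryloxy acrylates can also lose the aryloxide by addition–elimination with alkoxide, and the chain has to be attached to a hindered, chelated phenol.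
- Comparison: in both plans an anion must pick the right electrophile. Here it chooses between two esters of similar reactivity, whereas the chosen plan removes the competing electrophile by carrying ring A as a carboxylate. Structurally the chosen plan is more convergent. In step count alternative 1 is expected to be equal or longer (ring A phenol, chain synthesis, conjugate addition, cyclization, deprotection: about eleven to twelve steps).

Alternative 2: Ring A is cut at C2–C1 and C2–C3 and built on the methylene carbon of benzofuranone A3. With catalytic KOC(CH3)3 the enolate of A3 would add in turn to both alkyne termini of diynone A4, each β to the ketone, closing ring A as the spiro cyclohexa-2,5-dienone A5 (racemic). Chlorination at C4, the nucleophilic α-carbon of the β-methoxy enone, then hydrolytic cleavage of the bond between the spiro carbon and the furanone carbonyl (driven by aromatization of ring A) and debenzylation would lead to 23.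
- In its favour: the ring A substitution pattern, the position of the chlorine and the difference between the two carboxyls (ester from A4, acid from the furanone ketone) all follow from the mechanism. On carboxyl differentiation and on placing the chlorine by reactivity rather than by purchase this plan is better than the chosen one. On ring B regiochemistry it is equal, since A3 fixes it as 16 does.
- Against it here: A4 combines an alkynyl ether, an ynone and an ynoate and would be hard to prepare and store. The first Michael addition has a choice on the ester-substituted alkyne (β to the ketone or β to the ester). The enolate can react at oxygen, the chlorination must prefer the dienone over the benzyloxy-activated ring B, and a quaternary stereocentre is built only to be destroyed.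
- Comparison: the step count is similar (roughly ten to twelve) and the convergence is the same. The alternative trades the unprecedented three-component coupling for an unusually sensitive reagent and a redox-neutral detour through a spiro compound.

Alternative 3: Ring A is cut at C6–C1 and C3–C2. The alkylidene benzofuranone A6, reachable from A3 by aldol condensation, would undergo a thermal [4+2] cycloaddition with the ketene-acetal diene A7 at its exocyclic alkene. Loss of methanol and of the silyl group on acidic work-up would give the spiro methoxycyclohexenone A8 (racemic, one diastereomer). A dehydrogenation across C1–C6 to the dienone level of A5, then the chlorination, fragmentation and debenzylation of alternative 2, would follow.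
- In its favour: neutral thermal conditions, components that are more stable than A4, and a strongly polarised diene that should control orientation. On precedent this plan is better than the chosen one, because the cycloaddition type is well established while the chosen key step is not. On differentiation of the carboxyls it shares the advantage of alternative 2.
- Against it here: the adduct is one oxidation level short, which adds a dehydrogenation. The ring oxygen donates into the dienophile and lowers its reactivity, and the ketone and the ester of A6 polarise the alkene in opposite senses. Two stereocentres are made and then erased.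
- Comparison: it is expected to be the longest of the four plans (about twelve to thirteen steps), whereas the chosen plan forms the ether and the C6' carboxyl in one operation on fully aromatic partners.

Key step: step 8

Assumption: 2-chloro-3-methoxyphenol (1) is taken as a purchasable phenol; it carries the chlorine between its two oxygens from the start, so the route contains no electrophilic chlorination of uncertain site selectivity.

## Steps

Step 1
Reactants: 1 2-chloro-3-methoxyphenol
Product: 4 4-(benzyloxy)-3-chloro-2-methoxyphenol, via potassium 3-chloro-4-hydroxy-2-methoxyphenyl sulfate 2 (not isolated), via potassium 4-(benzyloxy)-3-chloro-2-methoxyphenyl sulfate 3 (not isolated)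
Conditions: K2S2O8, 10% aq KOH, 10 °C → rt; BnCl, EtOH, 70 °C; Et2O wash; then aq HCl (pH 1), 85 °C
Reagents that add atoms: K2S2O8, [K+].[K+].[O-]S(=O)(=O)OOS(=O)(=O)[O-]; benzyl chloride, ClCc1ccccc1
Why: Elbs persulfate oxidation: the phenoxide of 1 attacks a peroxide oxygen through its para carbon, so the new oxygen enters next to the methoxy carbon and is held as sulfate 2 while the original phenoxide stays free. Williamson benzylation of that phenoxide gives 3, and acid hydrolysis of the aryl sulfate then frees only the new hydroxyl, so the two oxygens are told apart without a selective alkylation.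

Step 2
Reactants: 4 4-(benzyloxy)-3-chloro-2-methoxyphenol
Product: 6 5-(benzyloxy)-4-chloro-2-hydroxy-3-methoxybenzaldehyde, via 4-(benzyloxy)-3-chloro-6-(hydroxymethyl)-2-methoxyphenol 5 (not isolated)
Conditions: MgCl2, Et3N, (CH2O)n, MeCN, reflux; aq HCl work-up
Reagents that add atoms: formaldehyde (as paraformaldehyde), C=O
Why: Magnesium-mediated ortho-formylation: the chloromagnesium phenoxide of 4 is hydroxymethylated at its only free ortho carbon (the other ortho and the para position are substituted), and the magnesium alkoxide of 5 is oxidised to the aldehyde by Oppenauer-type hydride transfer to a second formaldehyde.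

Step 3
Reactants: 6 5-(benzyloxy)-4-chloro-2-hydroxy-3-methoxybenzaldehyde
Product: 7 5-(benzyloxy)-4-chloro-2-hydroxy-3-methoxybenzoic acid
Conditions: NaClO2, NaH2PO4, 2-methyl-2-butene, t-BuOH/H2O, rt
Reagents that add atoms: NaClO2, [Na+].[O-]Cl=O
Why: Pinnick oxidation: chlorous acid adds to the aldehyde and fragments to the acid, while 2-methyl-2-butene removes HOCl so that the electron-rich ring is not chlorinated. Benzyl ether, phenol and aryl chloride are not affected.

Step 4
Reactants: 8 orcinol (5-methylbenzene-1,3-diol)
Product: 9 3-(benzyloxy)-5-methylphenol
Conditions: BnBr (1 equiv), K2CO3, acetone, reflux; 8 in excess (3 equiv)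
Reagents that add atoms: benzyl bromide, BrCc1ccccc1
Why: Williamson etherification of a symmetric diol; with 8 in excess the mono-ether should predominate, and the water-soluble surplus of 8 is washed out.

Step 5
Reactants: 9 3-(benzyloxy)-5-methylphenol
Product: 10 3-(benzyloxy)-5-methylphenyl N-isopropylcarbamate
Conditions: i-PrNCO, Et3N (cat.), CH2Cl2, rt
Reagents that add atoms: isopropyl isocyanate, CC(C)N=C=O
Why: Base-catalysed addition of the phenol to the isocyanate gives the N-monosubstituted carbamate, a strong directing group for metalation that can later be removed under mild base.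

Step 6
Reactants: 10 3-(benzyloxy)-5-methylphenyl N-isopropylcarbamate
Product: 14 3-(benzyloxy)-5-methyl-2-(trimethylsilyl)phenyl N-isopropylcarbamate, via N-silyl carbamate 11 (not isolated), via aryllithium 12 (not isolated), via C,N-bis-silyl carbamate 13 (not isolated)
Conditions: TBSOTf, TMEDA, Et2O, 0 °C → rt; n-BuLi, TMEDA, −78 °C; TMSCl, −78 °C → rt; aq NaHSO4
Reagents that add atoms: chlorotrimethylsilane, C[Si](C)(C)Cl
Why: Directed ortho-metalation: after transient N-silylation (11) the carbamate and the benzyloxy group cooperate, so n-BuLi/TMEDA should remove the proton on the carbon between the two oxygens (12) faster than any other ring or benzylic proton at −78 °C. TMSCl traps the aryllithium (13) and the N–Si bond is hydrolysed on acidic work-up.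

Step 7
Reactants: 14 3-(benzyloxy)-5-methyl-2-(trimethylsilyl)phenyl N-isopropylcarbamate
Product: 16 3-(benzyloxy)-5-methyl-2-(trimethylsilyl)phenyl trifluoromethanesulfonate, via 3-(benzyloxy)-5-methyl-2-(trimethylsilyl)phenol 15 (not isolated)
Conditions: DBU, Et2NH, MeCN, 40 °C; then PhNTf2, rt
Reagents that add atoms: N-phenylbis(trifluoromethanesulfonimide), O=S(=O)(N(c1ccccc1)S(=O)(=O)C(F)(F)F)C(F)(F)F
Why: E1cB cleavage of the N-monosubstituted carbamate by DBU releases isopropyl isocyanate, which diethylamine scavenges as a urea, and the hindered phenoxide of 15 is sulfonylated in the same flask by PhNTf2. The C–Si bond survives these fluoride-free conditions.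

Step 8
Reactants: 7 5-(benzyloxy)-4-chloro-2-hydroxy-3-methoxybenzoic acid; 16 3-(benzyloxy)-5-methyl-2-(trimethylsilyl)phenyl trifluoromethanesulfonate; 17 carbon dioxide
Product: 21 6-(benzyloxy)-2-[4-(benzyloxy)-6-carboxy-3-chloro-2-methoxyphenoxy]-4-methylbenzoic acid, via dipotassium salt 18 (not isolated), via 3-(benzyloxy)-5-methylbenzyne 19 (not isolated), via aryl anion 20 (not isolated)
Conditions: KH (2.0 equiv), THF, 0 °C → rt; then CO2 (1 atm), KF, 18-crown-6, 16 (1.5 equiv, slow addition), 0 °C → rt; aq HCl
Reagents that add atoms: carbon dioxide (17), O=C=O
Why: Proposed new method: KH converts 7 into the proton-free dipotassium salt 18 (H2 leaves the flask); fluoride then attacks silicon in 16 and triflate is lost in a 1,2-elimination to give aryne 19. The phenoxide oxygen of 18, far more nucleophilic than its carboxylate, should add to the aryne carbon meta to the benzyloxy group (C1'), the more distorted and more electrophilic terminus, which leaves the negative charge on C6' next to the inductively withdrawing oxygen. Aryl anion 20, paired with crown-complexed potassium in a medium without acidic protons, should be captured by dissolved 17 to form the C6' carboxylate, and acidification gives 21. The closest known reaction types are the O-arylation of phenoxides by arynes released from 2-(trimethylsilyl)aryl triflates and the three-component coupling of such arynes with amines and CO2 to anthranilic acids; combining a phenoxide, an aryne and CO2 is the new element. No ring is closed and no stereocentre is formed. Site selectivity rests on the 3-benzyloxy group of 19, carboxylation over protonation on the absence of proton donors (KH as base, THF instead of acetonitrile), and xanthone formation is excluded because ring A offers the anion a carboxylate and not an ester. Slow addition of 16 keeps the aryne concentration low so that 20 meets CO2 and not a second aryne.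

Step 9
Reactants: 21 6-(benzyloxy)-2-[4-(benzyloxy)-6-carboxy-3-chloro-2-methoxyphenoxy]-4-methylbenzoic acid
Product: 22 6-(benzyloxy)-2-[4-(benzyloxy)-3-chloro-2-methoxy-6-(methoxycarbonyl)phenoxy]-4-methylbenzoic acid
Conditions: HCl (1.25 M in MeOH), 45 °C, monitored
Reagents that add atoms: methanol, CO
Why: Fischer esterification under kinetic control: the ring A carboxyl has one ortho substituent and forms the tetrahedral intermediate readily, whereas the ring B carboxyl is flanked by two ortho oxygens and should be esterified much more slowly by the addition–elimination pathway. The moderate temperature also guards against protodecarboxylation of the electron-rich ring B acid.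

Step 10
Reactants: 22 6-(benzyloxy)-2-[4-(benzyloxy)-3-chloro-2-methoxy-6-(methoxycarbonyl)phenoxy]-4-methylbenzoic acid
Product: 23 2-[3-chloro-4-hydroxy-2-methoxy-6-(methoxycarbonyl)phenoxy]-6-hydroxy-4-methylbenzoic acid
Conditions: BCl3, C6HMe5, CH2Cl2, −78 °C; then H2O
Reagents that add atoms: none
Why: Lewis acid debenzylation: BCl3 coordinates the benzyl ether oxygens and the benzyl cations are captured by pentamethylbenzene (Friedel–Crafts), which protects the electron-rich rings from C-benzylation. At −78 °C the methyl ether, the methyl ester and the aryl chloride, which hydrogenolysis would endanger, should be retained.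

## Compound list

1 | 2-chloro-3-methoxyphenol | COc1cccc(O)c1Cl | starting material
2 | potassium 3-chloro-4-hydroxy-2-methoxyphenyl sulfate | COc1c(OS(=O)(=O)[O-])ccc(O)c1Cl.[K+] | intermediate (not isolated)
3 | potassium 4-(benzyloxy)-3-chloro-2-methoxyphenyl sulfate | COc1c(OS(=O)(=O)[O-])ccc(OCc2ccccc2)c1Cl.[K+] | intermediate (not isolated)
4 | 4-(benzyloxy)-3-chloro-2-methoxyphenol | COc1c(O)ccc(OCc2ccccc2)c1Cl | intermediate
5 | 4-(benzyloxy)-3-chloro-6-(hydroxymethyl)-2-methoxyphenol (present as its magnesium salt) | COc1c(O)c(CO)cc(OCc2ccccc2)c1Cl | intermediate (not isolated)
6 | 5-(benzyloxy)-4-chloro-2-hydroxy-3-methoxybenzaldehyde | COc1c(O)c(C=O)cc(OCc2ccccc2)c1Cl | intermediate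
7 | 5-(benzyloxy)-4-chloro-2-hydroxy-3-methoxybenzoic acid | COc1c(O)c(C(=O)O)cc(OCc2ccccc2)c1Cl | intermediate
8 | orcinol (5-methylbenzene-1,3-diol) | Cc1cc(O)cc(O)c1 | starting material
9 | 3-(benzyloxy)-5-methylphenol | Cc1cc(O)cc(OCc2ccccc2)c1 | intermediate
10 | 3-(benzyloxy)-5-methylphenyl N-isopropylcarbamate | Cc1cc(OCc2ccccc2)cc(OC(=O)NC(C)C)c1 | intermediate
11 | 3-(benzyloxy)-5-methylphenyl N-(tert-butyldimethylsilyl)-N-isopropylcarbamate | Cc1cc(OCc2ccccc2)cc(OC(=O)N(C(C)C)[Si](C)(C)C(C)(C)C)c1 | intermediate (not isolated)
12 | 2-lithio derivative of 11 (lithium on the carbon between the two oxygens) | Cc1cc(OCc2ccccc2)c([Li])c(OC(=O)N(C(C)C)[Si](C)(C)C(C)(C)C)c1 | intermediate (not isolated)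
13 | 3-(benzyloxy)-5-methyl-2-(trimethylsilyl)phenyl N-(tert-butyldimethylsilyl)-N-isopropylcarbamate | Cc1cc(OCc2ccccc2)c([Si](C)(C)C)c(OC(=O)N(C(C)C)[Si](C)(C)C(C)(C)C)c1 | intermediate (not isolated)
14 | 3-(benzyloxy)-5-methyl-2-(trimethylsilyl)phenyl N-isopropylcarbamate | Cc1cc(OCc2ccccc2)c([Si](C)(C)C)c(OC(=O)NC(C)C)c1 | intermediate
15 | 3-(benzyloxy)-5-methyl-2-(trimethylsilyl)phenol | Cc1cc(O)c([Si](C)(C)C)c(OCc2ccccc2)c1 | intermediate (not isolated)
16 | 3-(benzyloxy)-5-methyl-2-(trimethylsilyl)phenyl trifluoromethanesulfonate | Cc1cc(OCc2ccccc2)c([Si](C)(C)C)c(OS(=O)(=O)C(F)(F)F)c1 | intermediate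
17 | carbon dioxide | O=C=O | starting material
18 | dipotassium 5-(benzyloxy)-4-chloro-3-methoxy-2-oxidobenzoate | COc1c([O-])c(C(=O)[O-])cc(OCc2ccccc2)c1Cl.[K+].[K+] | intermediate (not isolated)
19 | 3-(benzyloxy)-5-methylbenzyne (triple bond between the former C–OTf and C–Si carbons) | CC1=CC#CC(OCc2ccccc2)=C1 | intermediate (not isolated)
20 | dipotassium salt of the C6' aryl anion of 5-(benzyloxy)-2-[3-(benzyloxy)-5-methylphenoxy]-4-chloro-3-methoxybenzoate | COc1c(Oc2cc(C)cc(OCc3ccccc3)[c-]2)c(C(=O)[O-])cc(OCc4ccccc4)c1Cl.[K+].[K+] | intermediate (not isolated)
21 | 6-(benzyloxy)-2-[4-(benzyloxy)-6-carboxy-3-chloro-2-methoxyphenoxy]-4-methylbenzoic acid | OC(=O)c1cc(OCc2ccccc2)c(Cl)c(OC)c1Oc1cc(C)cc(OCc2ccccc2)c1C(=O)O | intermediate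
22 | 6-(benzyloxy)-2-[4-(benzyloxy)-3-chloro-2-methoxy-6-(methoxycarbonyl)phenoxy]-4-methylbenzoic acid | COC(=O)c1cc(OCc2ccccc2)c(Cl)c(OC)c1Oc1cc(C)cc(OCc2ccccc2)c1C(=O)O | intermediate
23 | 2-[3-chloro-4-hydroxy-2-methoxy-6-(methoxycarbonyl)phenoxy]-6-hydroxy-4-methylbenzoic acid | COC(=O)c1cc(O)c(Cl)c(OC)c1Oc1cc(C)cc(O)c1C(=O)O | target

## Step count and risks

Total step count: 10. Longest linear sequence: 7 steps (8 → 9 → 10 → 14 → 16 → 21 → 22 → 23); the ring A branch contributes 3 steps before the coupling.

Step 8 (key step, proposed new method). The most likely failure is protonation of the aryl anion before it meets CO2, which would leave C6' without its carboxyl. Competing addition of the carboxylate oxygen instead of the phenoxide, or sluggish aryne release because fluoride is tied up by CO2, are further risks. Fallback in known chemistry, setting out from 7 and coming back at 21: an Ullmann ether condensation. 3-Bromo-5-methylphenol F1 (purchased) would be benzylated (BnBr, K2CO3) to 1-(benzyloxy)-3-bromo-5-methylbenzene F2. Deprotonation between bromine and oxygen with LiN(i-Pr)2 at −78 °C and carboxylation with CO2 would give 2-(benzyloxy)-6-bromo-4-methylbenzoic acid F3. Copper-mediated coupling of F3 with 7 (CuI, Cs2CO3, N,N-dimethylglycine, 1,4-dioxane, 100 °C), helped by the ortho-carboxylate effect, would give 21, and the route would continue with step 9.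

Step 1. The Elbs oxidation may stop at low conversion, and radical coupling or ortho attack of the phenoxide may consume material. Fallback setting out from 1 and coming back at 4: Teuber oxidation of 1 with (KSO3)2NO (KH2PO4 buffer, H2O/acetone) to 2-chloro-3-methoxy-1,4-benzoquinone F4, then reduction with Na2S2O4 to 2-chloro-3-methoxybenzene-1,4-diol F5. Mono-benzylation with one equivalent of K2CO3 and BnBr should favour the more acidic hydroxyl next to chlorine and give 4; this relies on an acidity difference rather than on the sulfate mask.

Step 6. Deprotonation of the benzylic CH2 of the benzyl ether (followed by Wittig rearrangement) or an anionic ortho-Fries shift of the carbamoyl group on warming may compete with silylation. Fallback setting out from 8 and coming back at 15: iodination of 8 between the hydroxyls (I2, NaHCO3, H2O) to 2-iodo-5-methylbenzene-1,3-diol F6, and mono-benzylation to 3-(benzyloxy)-2-iodo-5-methylphenol F7. O-Silylation with hexamethyldisilazane would give [3-(benzyloxy)-2-iodo-5-methylphenoxy]trimethylsilane F8. Iodine–lithium exchange with n-BuLi at −78 °C would trigger a retro-Brook shift of silicon from oxygen to carbon and give the lithium salt of 15, which Tf2O would convert into 16 in the same flask.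

Step 9. Loss of chemoselectivity (esterification of the ring B carboxyl as well) or acid-induced protodecarboxylation of the 2,6-dioxygenated acid may occur. Fallback setting out from 7 and coming back at 22, in which the two carboxyl carbons differ in oxidation state from the start: Fischer esterification of 7 (H2SO4, MeOH, reflux) to methyl 5-(benzyloxy)-4-chloro-2-hydroxy-3-methoxybenzoate F9. 3-Fluoro-5-methylphenol F10 (purchased) would be benzylated to 1-(benzyloxy)-3-fluoro-5-methylbenzene F11, then lithiated between fluorine and oxygen (n-BuLi, THF, −78 °C) and formylated with DMF to 2-(benzyloxy)-6-fluoro-4-methylbenzaldehyde F12. Nucleophilic aromatic substitution of the fluoride in F12 by the phenoxide of F9 (Cs2CO3, DMSO, 90 °C) would give methyl 5-(benzyloxy)-2-[3-(benzyloxy)-2-formyl-5-methylphenoxy]-4-chloro-3-methoxybenzoate F13, and Pinnick oxidation (NaClO2, NaH2PO4, 2-methyl-2-butene) of the aldehyde would give 22.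

## Further compounds

F1 | step 8 | 3-bromo-5-methylphenol (purchased) | Cc1cc(O)cc(Br)c1
F2 | step 8 | 1-(benzyloxy)-3-bromo-5-methylbenzene | Cc1cc(Br)cc(OCc2ccccc2)c1
F3 | step 8 | 2-(benzyloxy)-6-bromo-4-methylbenzoic acid | Cc1cc(Br)c(C(=O)O)c(OCc2ccccc2)c1
F4 | step 1 | 2-chloro-3-methoxy-1,4-benzoquinone | COC1=C(Cl)C(=O)C=CC1=O
F5 | step 1 | 2-chloro-3-methoxybenzene-1,4-diol | COc1c(O)ccc(O)c1Cl
F6 | step 6 | 2-iodo-5-methylbenzene-1,3-diol | Cc1cc(O)c(I)c(O)c1
F7 | step 6 | 3-(benzyloxy)-2-iodo-5-methylphenol | Cc1cc(O)c(I)c(OCc2ccccc2)c1
F8 | step 6 | [3-(benzyloxy)-2-iodo-5-methylphenoxy]trimethylsilane | Cc1cc(O[Si](C)(C)C)c(I)c(OCc2ccccc2)c1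
F9 | step 9 | methyl 5-(benzyloxy)-4-chloro-2-hydroxy-3-methoxybenzoate | COC(=O)c1cc(OCc2ccccc2)c(Cl)c(OC)c1O
F10 | step 9 | 3-fluoro-5-methylphenol (purchased) | Cc1cc(O)cc(F)c1
F11 | step 9 | 1-(benzyloxy)-3-fluoro-5-methylbenzene | Cc1cc(F)cc(OCc2ccccc2)c1
F12 | step 9 | 2-(benzyloxy)-6-fluoro-4-methylbenzaldehyde | Cc1cc(F)c(C=O)c(OCc2ccccc2)c1
F13 | step 9 | methyl 5-(benzyloxy)-2-[3-(benzyloxy)-2-formyl-5-methylphenoxy]-4-chloro-3-methoxybenzoate | COC(=O)c1cc(OCc2ccccc2)c(Cl)c(OC)c1Oc1cc(C)cc(OCc2ccccc2)c1C=O
A1 | alternative 1 | 1-tert-butyl 7-methyl (2E,5Z)-3-[3-chloro-2-methoxy-6-(methoxycarbonyl)-4-(methoxymethoxy)phenoxy]-5-methylhepta-2,5-dienedioate | COC(=O)c1cc(OCOC)c(Cl)c(OC)c1O/C(=C/C(=O)OC(C)(C)C)C/C(C)=C\C(=O)OC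
A2 | alternative 1 | tert-butyl 2-[3-chloro-2-methoxy-6-(methoxycarbonyl)-4-(methoxymethoxy)phenoxy]-6-hydroxy-4-methylbenzoate | COC(=O)c1cc(OCOC)c(Cl)c(OC)c1Oc1cc(C)cc(O)c1C(=O)OC(C)(C)C
A3 | alternative 2 | 4-(benzyloxy)-6-methyl-1-benzofuran-3(2H)-one | O=C1COc2cc(C)cc(OCc3ccccc3)c21
A4 | alternative 2 | methyl 6-methoxy-4-oxohexa-2,5-diynoate | COC#CC(=O)C#CC(=O)OC
A5 | alternative 2 | methyl 4-(benzyloxy)-2'-methoxy-6-methyl-3,4'-dioxo-3H-spiro[1-benzofuran-2,1'-cyclohexane]-2',5'-diene-6'-carboxylate (racemic, one enantiomer drawn) | COC(=O)C1=CC(=O)C=C(OC)[C@]12Oc3cc(C)cc(OCc4ccccc4)c3C2=O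
A6 | alternative 3 | methyl (2Z)-[4-(benzyloxy)-6-methyl-3-oxo-1-benzofuran-2(3H)-ylidene]acetate | COC(=O)/C=C1\Oc2cc(C)cc(OCc3ccccc3)c2C1=O
A7 | alternative 3 | 1,1-dimethoxy-3-(trimethylsilyloxy)buta-1,3-diene | COC(OC)=CC(=C)O[Si](C)(C)C
A8 | alternative 3 | methyl 4-(benzyloxy)-2'-methoxy-6-methyl-3,4'-dioxo-3H-spiro[1-benzofuran-2,1'-cyclohexan]-2'-ene-6'-carboxylate (racemic, one diastereomer drawn) | COC(=O)[C@@H]1CC(=O)C=C(OC)[C@]12Oc3cc(C)cc(OCc4ccccc4)c3C2=O
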